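**Assumption:** the SMILES is read as the (2S,3R)-trans-2,3-dihydrobenzofuran; aldehyde 8 is extracted and used crude the same day, so it counts as isolated.

## Retrosynthetic overview
1. Target ⇐ DIBAL reduction of a cinnamate diacetate ⇐ Heck coupling of a 5-bromo-2,3-dihydrobenzofuran with methyl acrylate.
2. Dihydrofuran ring (the only ring built, closed last) ⇐ acid-mediated C2–O closure of a 2-(2-hydroxyaryl)-1-(4-hydroxyaryl)propane-1,3-diol; C3 steers C2 to trans.
3. C2–C3 bond ⇐ Evans syn boron aldol of an (S)-4-benzyl-N-(arylacetyl)oxazolidinone with MOM-protected syringaldehyde; the auxiliary sets C3.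
4. Arylacetic acid ⇐ 4-bromoguaiacol by O-allylation, aromatic Claisen rearrangement, MOM protection and oxidative cleavage of the allyl group.
5. Both benzene rings are purchased (4-bromoguaiacol, syringaldehyde).

## Route

**Step 1**
Reactants: 1 4-bromo-2-methoxyphenol; 2 allyl bromide
Product: 3 1-(allyloxy)-4-bromo-2-methoxybenzene
Conditions: K2CO3, acetone, reflux
Reagents that add atoms: none
Why: Williamson ether synthesis, the phenoxide displacing bromide from the unhindered allylic carbon; no stereocentre.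

**Step 2**
Reactants: 3 1-(allyloxy)-4-bromo-2-methoxybenzene
Product: 5 2-allyl-4-bromo-6-methoxyphenol, via ortho-dienone 4 (not isolated)
Conditions: PhNEt2, 195 °C
Reagents that add atoms: none
Why: Aromatic Claisen rearrangement, a [3,3]-shift to the only free ortho carbon followed by tautomerisation of dienone 4 to the phenol; no stereocentre remains.

**Step 3**
Reactants: 5 2-allyl-4-bromo-6-methoxyphenol
Product: 6 1-allyl-5-bromo-3-methoxy-2-(methoxymethoxy)benzene
Conditions: MOMCl, i-Pr2NEt, CH2Cl2, 0 °C → rt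
Reagents that add atoms: chloromethyl methyl ether, COCCl
Why: O-alkylation of the phenol gives a MOM acetal that survives oxidation, boron enolate chemistry and hydride, and is removed by the acid that later closes the ring.

**Step 4**
Reactants: 6 1-allyl-5-bromo-3-methoxy-2-(methoxymethoxy)benzene
Product: 8 2-[5-bromo-3-methoxy-2-(methoxymethoxy)phenyl]acetaldehyde, via vicinal diol 7 (not isolated)
Conditions: OsO4 (2 mol%), NaIO4, 2,6-lutidine, dioxane/H2O 3:1, rt
Reagents that add atoms: osmium tetroxide, O=[Os](=O)(=O)=O (oxygen donor, catalytic); sodium periodate, [Na+].[O-]I(=O)(=O)=O (terminal oxidant)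
Why: Lemieux–Johnson oxidation, in which dihydroxylation of the terminal alkene and periodate cleavage of diol 7 remove one carbon as formaldehyde, with lutidine suppressing over-oxidation.

**Step 5**
Reactants: 8 2-[5-bromo-3-methoxy-2-(methoxymethoxy)phenyl]acetaldehyde
Product: 9 2-[5-bromo-3-methoxy-2-(methoxymethoxy)phenyl]acetic acid
Conditions: NaClO2, NaH2PO4, 2-methyl-2-butene, t-BuOH/H2O, 0 °C → rt
Reagents that add atoms: sodium chlorite, [Na+].[O-]Cl=O
Why: Pinnick oxidation converts the aldehyde to the acid at pH about 4, where the MOM ether and aryl bromide are inert and the alkene scavenger removes HOCl before it chlorinates the ring.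

**Step 6**
Reactants: 9 2-[5-bromo-3-methoxy-2-(methoxymethoxy)phenyl]acetic acid; 10 (S)-4-benzyl-2-oxazolidinone
Product: 12 (S)-4-benzyl-3-{2-[5-bromo-3-methoxy-2-(methoxymethoxy)phenyl]acetyl}oxazolidin-2-one, via mixed pivalic anhydride 11 (not isolated)
Conditions: PivCl, Et3N, THF, −20 °C; then 10, LiCl, rt
Reagents that add atoms: none
Why: N-acylation through the mixed anhydride, the LiCl-activated oxazolidinone attacking the unhindered arylacetyl carbonyl, which avoids BuLi (Br–Li exchange) and a ketene-prone acid chloride.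

**Step 7**
Reactants: 13 syringaldehyde (4-hydroxy-3,5-dimethoxybenzaldehyde)
Product: 14 3,5-dimethoxy-4-(methoxymethoxy)benzaldehyde
Conditions: MOMCl, i-Pr2NEt, CH2Cl2, 0 °C → rt
Reagents that add atoms: chloromethyl methyl ether, COCCl
Why: MOM protection of the acidic phenol prevents it from quenching the boron enolate and is removed in the same acid step as the other MOM group.

**Step 8**
Reactants: 12 (S)-4-benzyl-3-{2-[5-bromo-3-methoxy-2-(methoxymethoxy)phenyl]acetyl}oxazolidin-2-one; 14 3,5-dimethoxy-4-(methoxymethoxy)benzaldehyde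
Product: 17 (S)-4-benzyl-3-{(2S,3S)-2-[5-bromo-3-methoxy-2-(methoxymethoxy)phenyl]-3-[3,5-dimethoxy-4-(methoxymethoxy)phenyl]-3-hydroxypropanoyl}oxazolidin-2-one, via Z-boron enolate 15 (not isolated), via boron aldolate 16 (not isolated)
Conditions: Bu2BOTf, i-Pr2NEt, CH2Cl2, 0 °C; 14, −78 → 0 °C; then pH 7 buffer, MeOH, 30% H2O2, 0 °C
Reagents that add atoms: none
Why: Evans syn aldol, in which the Z-dibutylboron enolate adds through a Zimmerman–Traxler chair on the face away from the auxiliary benzyl group, giving the (2S,3S) adduct whose α-carbon becomes C3 (R) of the target.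

**Step 9**
Reactants: 17 the Evans syn-aldol adduct
Product: 18 (1S,2R)-2-[5-bromo-3-methoxy-2-(methoxymethoxy)phenyl]-1-[3,5-dimethoxy-4-(methoxymethoxy)phenyl]propane-1,3-diol
Conditions: LiBH4, MeOH (1 equiv), THF, 0 °C
Reagents that add atoms: none
Why: Reductive cleavage of the exocyclic imide carbonyl gives the primary alcohol and returns the auxiliary under conditions too mild for retro-aldol or α-epimerisation, so both stereocentres are kept.

**Step 10**
Reactants: 18 the bis-MOM 1,3-diol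
Product: 20 4-[(2S,3R)-5-bromo-3-(hydroxymethyl)-7-methoxy-2,3-dihydrobenzofuran-2-yl]-2,6-dimethoxyphenol, via MOM-free tetraol 19 (not isolated)
Conditions: conc. HCl (aq.), MeOH, 50 °C
Reagents that add atoms: none
Why: Acid cleaves both MOM acetals and ionises the syringyl carbinol to a p-hydroxybenzyl cation (protonated quinone methide) that the ortho-phenol traps in an SN1 5-ring etherification; reversible ionisation at C2 gives the thermodynamic trans ring, so C3 from the aldol fixes C2 as S.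

**Step 11**
Reactants: 20 the bromo-dihydrobenzofuran phenol alcohol
Product: 21 4-[(2S,3R)-3-(acetoxymethyl)-5-bromo-7-methoxy-2,3-dihydrobenzofuran-2-yl]-2,6-dimethoxyphenyl acetate
Conditions: Ac2O, pyridine, DMAP (cat.), CH2Cl2, rt
Reagents that add atoms: acetic anhydride, CC(=O)OC(C)=O
Why: DMAP-catalysed acetylation masks the oxidation-prone phenol and the primary alcohol for the palladium step with groups that the final hydride reduction removes.

**Step 12**
Reactants: 21 the bromo diacetate; 22 methyl acrylate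
Product: 23 methyl (E)-3-[(2S,3R)-2-(4-acetoxy-3,5-dimethoxyphenyl)-3-(acetoxymethyl)-7-methoxy-2,3-dihydrobenzofuran-5-yl]acrylate
Conditions: Pd2(dba)3 (2 mol%), [HP(t-Bu)3]BF4 (8 mol%), Cy2NMe, dioxane, 70 °C
Reagents that add atoms: none
Why: Mizoroki–Heck reaction, where the electron-rich phosphine enables oxidative addition into the electron-rich aryl bromide and syn-insertion/syn-β-hydride elimination gives only the E-cinnamate, without touching C2 or C3.

**Step 13**
Reactants: 23 the cinnamate diacetate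
Product: 24 4-[(2S,3R)-3-(hydroxymethyl)-5-[(E)-3-hydroxyprop-1-en-1-yl]-7-methoxy-2,3-dihydrobenzofuran-2-yl]-2,6-dimethoxyphenol (target)
Conditions: DIBAL-H (8 equiv), CH2Cl2, −78 → 0 °C; Rochelle salt
Reagents that add atoms: none
Why: DIBAL reduces the enoate 1,2 to the E-allylic alcohol and reductively cleaves both acetates in one operation, and the neutral tartrate work-up protects the acid-sensitive cinnamyl alcohol.

## Compound list
1 | 4-bromo-2-methoxyphenol | COc1cc(Br)ccc1O | starting material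
2 | allyl bromide | C=CCBr | starting material
3 | 1-(allyloxy)-4-bromo-2-methoxybenzene | C=CCOc1ccc(Br)cc1OC | intermediate
4 | 6-allyl-4-bromo-2-methoxycyclohexa-2,4-dien-1-one (racemic, not isolated) | O=C1C(OC)=CC(Br)=CC1CC=C | intermediate
5 | 2-allyl-4-bromo-6-methoxyphenol | C=CCc1cc(Br)cc(OC)c1O | intermediate
6 | 1-allyl-5-bromo-3-methoxy-2-(methoxymethoxy)benzene | C=CCc1cc(Br)cc(OC)c1OCOC | intermediate
7 | 3-[5-bromo-3-methoxy-2-(methoxymethoxy)phenyl]propane-1,2-diol (racemic, not isolated) | OCC(O)Cc1cc(Br)cc(OC)c1OCOC | intermediate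
8 | 2-[5-bromo-3-methoxy-2-(methoxymethoxy)phenyl]acetaldehyde | O=CCc1cc(Br)cc(OC)c1OCOC | intermediate
9 | 2-[5-bromo-3-methoxy-2-(methoxymethoxy)phenyl]acetic acid | OC(=O)Cc1cc(Br)cc(OC)c1OCOC | intermediate
10 | (S)-4-benzyl-2-oxazolidinone | O=C1N[C@@H](Cc2ccccc2)CO1 | starting material
11 | 2-[5-bromo-3-methoxy-2-(methoxymethoxy)phenyl]acetic pivalic anhydride (not isolated) | CC(C)(C)C(=O)OC(=O)Cc1cc(Br)cc(OC)c1OCOC | intermediate
12 | (S)-4-benzyl-3-{2-[5-bromo-3-methoxy-2-(methoxymethoxy)phenyl]acetyl}oxazolidin-2-one | COCOc1c(OC)cc(Br)cc1CC(=O)N1[C@@H](Cc2ccccc2)COC1=O | intermediate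
13 | syringaldehyde (4-hydroxy-3,5-dimethoxybenzaldehyde) | COc1cc(C=O)cc(OC)c1O | starting material
14 | 3,5-dimethoxy-4-(methoxymethoxy)benzaldehyde | COCOc1c(OC)cc(C=O)cc1OC | intermediate
15 | (Z)-dibutylboron enolate of 12 (not isolated) | CCCCB(CCCC)O/C(=C\c1cc(Br)cc(OC)c1OCOC)N1[C@@H](Cc2ccccc2)COC1=O | intermediate
16 | O-dibutylboryl aldolate of 17 (not isolated) | COCOc1c(OC)cc([C@@H](OB(CCCC)CCCC)[C@@H](C(=O)N2[C@@H](Cc3ccccc3)COC2=O)c2cc(Br)cc(OC)c2OCOC)cc1OC | intermediate
17 | (S)-4-benzyl-3-{(2S,3S)-2-[5-bromo-3-methoxy-2-(methoxymethoxy)phenyl]-3-[3,5-dimethoxy-4-(methoxymethoxy)phenyl]-3-hydroxypropanoyl}oxazolidin-2-one | COCOc1c(OC)cc([C@@H](O)[C@@H](C(=O)N2[C@@H](Cc3ccccc3)COC2=O)c2cc(Br)cc(OC)c2OCOC)cc1OC | intermediate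
18 | (1S,2R)-2-[5-bromo-3-methoxy-2-(methoxymethoxy)phenyl]-1-[3,5-dimethoxy-4-(methoxymethoxy)phenyl]propane-1,3-diol | COCOc1c(OC)cc([C@@H](O)[C@@H](CO)c2cc(Br)cc(OC)c2OCOC)cc1OC | intermediate
19 | (1S,2R)-2-(5-bromo-2-hydroxy-3-methoxyphenyl)-1-(4-hydroxy-3,5-dimethoxyphenyl)propane-1,3-diol (not isolated) | COc1cc([C@@H](O)[C@@H](CO)c2cc(Br)cc(OC)c2O)cc(OC)c1O | intermediate
20 | 4-[(2S,3R)-5-bromo-3-(hydroxymethyl)-7-methoxy-2,3-dihydrobenzofuran-2-yl]-2,6-dimethoxyphenol | COc1cc([C@H]2Oc3c(OC)cc(Br)cc3[C@@H]2CO)cc(OC)c1O | intermediate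
21 | 4-[(2S,3R)-3-(acetoxymethyl)-5-bromo-7-methoxy-2,3-dihydrobenzofuran-2-yl]-2,6-dimethoxyphenyl acetate | COc1cc([C@H]2Oc3c(OC)cc(Br)cc3[C@@H]2COC(C)=O)cc(OC)c1OC(C)=O | intermediate
22 | methyl acrylate | C=CC(=O)OC | starting material
23 | methyl (E)-3-[(2S,3R)-2-(4-acetoxy-3,5-dimethoxyphenyl)-3-(acetoxymethyl)-7-methoxy-2,3-dihydrobenzofuran-5-yl]acrylate | COc1cc([C@H]2Oc3c(OC)cc(/C=C/C(=O)OC)cc3[C@@H]2COC(C)=O)cc(OC)c1OC(C)=O | intermediate
24 | 4-[(2S,3R)-3-(hydroxymethyl)-5-[(E)-3-hydroxyprop-1-en-1-yl]-7-methoxy-2,3-dihydrobenzofuran-2-yl]-2,6-dimethoxyphenol | COc1cc([C@H]2Oc3c(OC)cc(/C=C/CO)cc3[C@@H]2CO)cc(OC)c1O | target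

## Summary
Total step count: 13. Longest linear sequence: 12 steps (steps 1–6 and 8–13 from 1; step 7 is a one-step branch from 13).

Three steps most likely to fail:

**Step 8 (aldol).** The ortho,ortho-disubstituted, rather acidic arylacetyl imide may add sluggishly to the electron-rich aldehyde, and the adduct can undergo retro-aldol or α-epimerisation on work-up. The fallback sets out from acid 9 and changes the acyl donor and the enolate metal. Acid 9 is coupled with (S)-4-benzylthiazolidine-2-thione (EDC·HCl, DMAP, CH2Cl2) to give 1-[(S)-4-benzyl-2-thioxothiazolidin-3-yl]-2-[5-bromo-3-methoxy-2-(methoxymethoxy)phenyl]ethan-1-one F1. Its chlorotitanium enolate (TiCl4, i-Pr2NEt, NMP, CH2Cl2, −78 °C) adds to aldehyde 14 in the Evans-syn sense to give (2S,3S)-1-[(S)-4-benzyl-2-thioxothiazolidin-3-yl]-2-[5-bromo-3-methoxy-2-(methoxymethoxy)phenyl]-3-[3,5-dimethoxy-4-(methoxymethoxy)phenyl]-3-hydroxypropan-1-one F2. The thioimide is cleaved directly by NaBH4 in wet THF at 0 °C, and the route is rejoined at diol 18.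

**Step 10 (MOM removal and ring closure).** On the free 1,3-diol the released formaldehyde can form a methylene acetal, the cation can lose the γ-CH2OH as formaldehyde to give a stilbene, or the benzylic methyl ether can persist. The fallback sets out from diol 18 and closes the ring on a mono-alcohol under anhydrous acid. The primary hydroxyl is acetylated selectively (AcCl, 2,4,6-collidine, CH2Cl2, −78 °C) to give (2R,3S)-2-[5-bromo-3-methoxy-2-(methoxymethoxy)phenyl]-3-[3,5-dimethoxy-4-(methoxymethoxy)phenyl]-3-hydroxypropyl acetate F3. TFA in CH2Cl2 (1:10, 0 °C) then removes both MOM groups and closes the trans ring to give [(2S,3R)-5-bromo-2-(4-hydroxy-3,5-dimethoxyphenyl)-7-methoxy-2,3-dihydrobenzofuran-3-yl]methyl acetate F4. Acetylation of the phenol (Ac2O, pyridine) brings the route back at diacetate 21.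

**Step 12 (Heck coupling).** The electron-rich aryl bromide may react slowly, and the aryl acetate may be partly lost under amine base and heat. The fallback sets out from diacetate 21 and installs the complete three-carbon allylic alcohol in one cross-coupling. Stille coupling with (E)-3-(tributylstannyl)prop-2-en-1-ol (Pd(PPh3)4, toluene, 100 °C, neutral) gives [(2S,3R)-2-(4-acetoxy-3,5-dimethoxyphenyl)-5-[(E)-3-hydroxyprop-1-en-1-yl]-7-methoxy-2,3-dihydrobenzofuran-3-yl]methyl acetate F5. Methanolysis of both acetates (K2CO3, MeOH, rt) bypasses 23 and comes back to the route at the target 24.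

## Further compounds
F1 | step 8 | 1-[(S)-4-benzyl-2-thioxothiazolidin-3-yl]-2-[5-bromo-3-methoxy-2-(methoxymethoxy)phenyl]ethan-1-one | COCOc1c(OC)cc(Br)cc1CC(=O)N1[C@@H](Cc2ccccc2)CSC1=S
F2 | step 8 | (2S,3S)-1-[(S)-4-benzyl-2-thioxothiazolidin-3-yl]-2-[5-bromo-3-methoxy-2-(methoxymethoxy)phenyl]-3-[3,5-dimethoxy-4-(methoxymethoxy)phenyl]-3-hydroxypropan-1-one | COCOc1c(OC)cc([C@@H](O)[C@@H](C(=O)N2[C@@H](Cc3ccccc3)CSC2=S)c2cc(Br)cc(OC)c2OCOC)cc1OC
F3 | step 10 | (2R,3S)-2-[5-bromo-3-methoxy-2-(methoxymethoxy)phenyl]-3-[3,5-dimethoxy-4-(methoxymethoxy)phenyl]-3-hydroxypropyl acetate | COCOc1c(OC)cc([C@@H](O)[C@@H](COC(C)=O)c2cc(Br)cc(OC)c2OCOC)cc1OC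
F4 | step 10 | [(2S,3R)-5-bromo-2-(4-hydroxy-3,5-dimethoxyphenyl)-7-methoxy-2,3-dihydrobenzofuran-3-yl]methyl acetate | COc1cc([C@H]2Oc3c(OC)cc(Br)cc3[C@@H]2COC(C)=O)cc(OC)c1O
F5 | step 12 | [(2S,3R)-2-(4-acetoxy-3,5-dimethoxyphenyl)-5-[(E)-3-hydroxyprop-1-en-1-yl]-7-methoxy-2,3-dihydrobenzofuran-3-yl]methyl acetate | COc1cc([C@H]2Oc3c(OC)cc(/C=C/CO)cc3[C@@H]2COC(C)=O)cc(OC)c1OC(C)=O
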